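**Turnover rate.** Divide the product fraction of the substrate charge by the catalyst fraction of that charge, then by the time. This ratio, the turnover frequency, counts product molecules per charged catalyst per minute. While substrate and partner stay nearly whole and the catalyst keeps working, you may freeze it at one temperature, and product is then rate times catalyst fraction times time.

| flask | substrate | partner | free catalyst | added ligand | temperature | remark | time |
|---|---|---|---|---|---|---|---|
| north | 0.40 M | 1.6 M | 2.9 mM | 9.7 mM | 55 °C | run made earlier |  |
| east | 0.40 M | 1.6 M | 3.9 mM | 9.7 mM | 70 °C | run made earlier |  |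
| beta | 0.40 M | 1.60 M | 3.0 mM | 9.7 mM | 80 °C |  | 40 min |
| theta | 0.40 M | 1.60 M | 2.0 mM | 9.7 mM | 60 °C |  | 40 min |

- north (time / min: product / %): 6.00: 0.5; 12.0: 0.8; 15.0: 0.1; 25.0: 2.0; 30.0: 2.1
- east (time / min: product / %): 1.50: 0.2; 2.50: 1.0; 5.00: 2.7; 10.0: 5.7; 20.0: 9.8

(each reading ± 0.5 percentage points)

* which of the two ends with the higher amount of product, in percent of the substrate charged ("neither" if they lie within 2 percentage points) (beta / theta / neither)
* product at the end, in percent of the substrate charged, beta
* product at the end, in percent of the substrate charged, theta

- a reading or a percentage of product counts all its forms, free or not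

**Two neighbours.** Theta looks nearly like north, so start there. North's last reading gives 0.0966 /min, and its scatter is about a quarter of that reading. East's reading at 10.0 min gives 0.585 /min, which is 6.06 times as much. Read as an Arrhenius line, that means an activation energy of 112 kJ/mol, so theta's frozen turnover rate is 0.179 /min. Against north, theta has 0.690 of the catalyst, 1.85 times the rate and 1.33 times the time, so my theta ends at 3.58%.

**Beta's fade.** Frozen at 80 °C, the rate is 1.78 /min, which would give beta 53.5%. But east's readings may slow: from 10.0 min to 20.0 min they run at 0.719 of their earlier pace, which reads as a fade of 0.0329 /min. This reading is weak, since the later stretch falls short of the earlier by 1.6 percentage points and the scatter of that difference is 1.1 points. Carrying the fade as read, beta reaches 29.7%, and I commit to that figure loosely, with beta the higher flask.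

**The forecast.** It names beta, with beta at 20% (10% to 33%) and theta at 3.3% (2.3% to 4.6%). Of the slowing it reads in east it says: “This points to product inhibition or catalyst loss”. My figures lie higher than its figures for beta and for theta.

**The result.** Beta ends at 26.9% and theta at 3.19%, so the higher flask is beta.

    partner + free catalyst → catalyst intermediate A (k = 0.0581 /M/s, Ea = 55.0 kJ/mol)
    catalyst intermediate A ⇌ catalyst intermediate B (K = 2.00, k = 0.107 /s, Ea = 89.0 kJ/mol, ΔH = 30.0 kJ/mol)
    substrate + catalyst intermediate B ⇌ catalyst intermediate C (K = 0.847 /M, k = 0.293 /M/s, Ea = 40.0 kJ/mol, ΔH = −18.0 kJ/mol)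
    catalyst intermediate C ⇌ free catalyst + product (K = 3.23 M, k = 0.622 /s, Ea = 73.0 kJ/mol, ΔH = 17.0 kJ/mol)
    free catalyst → spent catalyst (k = 3.95 × 10⁻⁴ /s, Ea = 96.0 kJ/mol)
    free catalyst + added ligand ⇌ idle complex A, settled at all times (K = 3770 /M, ΔH = −49.0 kJ/mol)
    free catalyst + product ⇌ idle complex B (K = 0.670 /M, k = 0.00155 /M/s, Ea = 59.0 kJ/mol, ΔH = −30.0 kJ/mol)
    (constants at 60 °C)

**The neighbour.** Theta's result is a turnover rate of 0.160 /min, against the frozen 0.179 /min. The neighbour flask is theta charged with 0.0080 M of free catalyst, 2.00% of the substrate charge, and the frozen rate gives it 14.3%. It reaches 23.1%, a turnover rate of 0.289 /min, which is 1.81 times theta's. At 40.0 min, idle complex A holds 72.7% of the neighbour's catalyst, against 86.0% in theta.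

The data come from a simulation with constants of no real substance, and the scatter is random.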